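**Plan**

- Numbering (briarane): ring C is C1, C10, C11, C12, C13, C14; the ten-membered ring is C1–C10; the butenolide is O–C7–C8=C17–C19(=O); methyls are C15 (on C1), C16 (on C5), C18 (on C17), C20 (on C11).
- Retrosynthesis: the oxirane is taken back to the C11=C12 alkene, then the C7–C8 bond and the lactone O–C19 bond are cut together. C7 is a carbinol carbon lying between the Z C5=C6 alkene and butenolide carbon C8, and C8 is cis across C8=C17 to the C19 carbonyl, so a C8 alkenyl metal adding to a C7 enal closes the ten-membered ring, creates C7 and lactonises.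
- The open precursor is cut at C2–C3 (ring-C aldehyde plus a homoallylic Grignard reagent carrying the Z alkene) and at C8–C17 (aldol with methyl propanoate, then Z enol triflate).
- Forward order: ring C from (R)-carvone; the C3–C7 chain from 4-methyl-5,6-dihydro-2H-pyran-2-one; C17–C19; ten-membered ring and butenolide in one step; the oxirane last.
- Stereochemistry: C14 is the carvone centre (Criegee rearrangement, retention); C1 by enolate methylation anti to it; a temporary C12 carbinol (epoxidation anti to isopropenyl) is relayed to C10 by Wharton transposition and Eschenmoser–Claisen rearrangement; C2 by CBS reduction; Z C5=C6 from the lactone ring; C7 in the ring closure; C11/C12 by diaxial bromohydrin opening and closure with inversion.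

Key step: step 22

Remark: ring C of the macrocyclic alkene is assumed to keep the half-chair with the C15 methyl and the C14 acetoxy group axial, as is usual for this ring system; the facial analysis of step 23 rests on this.

**Route**

Step 1
Reactants: 1 (R)-carvone
Product: 3 6-(benzyloxymethyl)carvone (trans epimer major; both epimers are used), via carvone lithium dienolate 2 (not isolated)
Conditions: LiN(iPr)2, THF, −78 °C; BnOCH2Cl, −78 → −20 °C
Reagents that add atoms: benzyl chloromethyl ether, ClCOCc1ccccc1
Why: Kinetic deprotonation at the α′ carbon gives the cross-conjugated lithium dienolate, which is C-alkylated by the reactive chloromethyl ether (enolate alkylation); the new centre is planarised again in step 2, so its configuration does not matter.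

Step 2
Reactants: 3 6-(benzyloxymethyl)carvone
Product: 5 6-(benzyloxymethyl)-6-methylcarvone (CH2OBn cis and CH3 trans to isopropenyl), via substituted lithium dienolate 4 (not isolated)
Conditions: LiN(iPr)2, THF, −78 °C; MeI, −78 → −40 °C
Reagents that add atoms: iodomethane, CI
Why: Enolate alkylation in which MeI approaches the planar dienolate anti to the neighbouring isopropenyl group, setting quaternary C1 with the methyl trans and the future C2 carbon cis to isopropenyl; the chelated β-alkoxy enolate is trapped cold before it can expel benzyloxide.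

Step 3
Reactants: 5 6-(benzyloxymethyl)-6-methylcarvone
Product: 6 epoxy ketone (oxirane trans to isopropenyl)
Conditions: H2O2 (30% aq), NaOH, MeOH, 0 °C
Reagents that add atoms: hydrogen peroxide, OO
Why: Weitz–Scheffer nucleophilic epoxidation, in which hydroperoxide adds to the enone β-carbon (C12) anti to the pseudo-equatorial isopropenyl group as with carvone itself and the enolate closes the oxirane on that face; the isolated alkene is inert.

Step 4
Reactants: 6 epoxy ketone
Product: 9 C14 acetate of the epoxy ketone, via methoxy hydroperoxide 7 (not isolated), via peroxyacetate 8 (not isolated)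
Conditions: O3, CH2Cl2/MeOH, −78 °C; Ac2O, Et3N, 4-(dimethylamino)pyridine (cat.), 0 °C → rt
Reagents that add atoms: ozone, [O-][O+]=O; methanol, CO
Why: Ozonolysis of the only electron-rich alkene in methanol gives the methoxy hydroperoxide, and its acetylation triggers the Criegee rearrangement in which C14 migrates to oxygen with retention; the ketone has no enolisable position (quaternary C1, oxirane C11), so the β-acetoxy ketone cannot eliminate.

Step 5
Reactants: 9 C14 acetate of the epoxy ketone
Product: 11 ring-C allylic alcohol (C10=C11 alkene; C12 hydroxyl trans to the acetate), via epoxy hydrazone 10 (not isolated)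
Conditions: N2H4·H2O, AcOH, MeOH, 0 °C → rt
Reagents that add atoms: none
Why: Wharton transposition, in which the hydrazone of the α,β-epoxy ketone opens the C11–O bond and loses N2 to give the C10=C11 alkene and the C12 carbinol with its C–O bond untouched; short exposure to buffered hydrazine should spare the hindered acetate.

Step 6
Reactants: 11 ring-C allylic alcohol
Product: 13 C10 dimethylacetamide (side chain cis to the C1 methyl; C11=C12 alkene), via ketene N,O-acetal 12 (not isolated)
Conditions: MeC(OMe)2NMe2, xylene, 140 °C
Reagents that add atoms: N,N-dimethylacetamide dimethyl acetal, CC(OC)(OC)N(C)C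
Why: Eschenmoser–Claisen rearrangement, a suprafacial [3,3] shift of the ketene N,O-acetal that delivers the acetamide carbon (C9) to C10 on the face that carried the C12–O bond, so C10 is set by 1,3-chirality transfer and the C11=C12 alkene is formed.

Step 7
Reactants: 13 C10 dimethylacetamide
Product: 14 primary alcohol at C2
Conditions: BCl3, C6HMe5, CH2Cl2, −78 °C
Reagents that add atoms: none
Why: Lewis-acid cleavage of the benzyl ether at low temperature with pentamethylbenzene as a non-basic benzyl-cation trap leaves the acetate, the amide and the trisubstituted alkene (which excludes hydrogenolysis) untouched.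

Step 8
Reactants: 14 primary alcohol at C2
Product: 15 C2 aldehyde
Conditions: Dess–Martin periodinane, NaHCO3, CH2Cl2, rt
Reagents that add atoms: none
Why: Dess–Martin oxidation of the neopentyl alcohol under buffered conditions gives the non-enolisable aldehyde without acetyl migration.

Step 9
Reactants: 16 4-methyl-5,6-dihydro-2H-pyran-2-one
Product: 17 (2Z)-3-methylpent-2-ene-1,5-diol
Conditions: LiAlH4, Et2O, 0 °C
Reagents that add atoms: none
Why: Hydride reduction (1,2-mode for the β,β-disubstituted enoate) opens the lactone to the diol, and the ring origin of the alkene fixes the Z geometry needed at C5=C6.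

Step 10
Reactants: 17 (2Z)-3-methylpent-2-ene-1,5-diol
Product: 18 (2Z)-1,5-dibromo-3-methylpent-2-ene
Conditions: CBr4, PPh3, CH2Cl2, 0 °C (diol added to the reagent)
Reagents that add atoms: carbon tetrabromide, BrC(Br)(Br)Br
Why: Appel bromination replaces both primary hydroxyls by SN2 displacement of the alkoxyphosphonium ions without allylic transposition or Z/E isomerisation, and inverse addition keeps cyclic ether formation down.

Step 11
Reactants: 18 (2Z)-1,5-dibromo-3-methylpent-2-ene
Product: 19 (Z)-5-bromo-3-methylpent-2-enyl 4-methoxybenzyl ether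
Conditions: 4-MeOC6H4CH2OH, NaH, THF, 0 °C; then 18 (slight excess), −20 → 0 °C
Reagents that add atoms: 4-methoxybenzyl alcohol, COc1ccc(CO)cc1
Why: Williamson ether synthesis in which the primary allylic bromide is displaced far faster than the unactivated homoallylic bromide, so one equivalent of alkoxide protects the C7 oxygen and leaves the C3 bromide for metallation.

Step 12
Reactants: 19 (Z)-5-bromo-3-methylpent-2-enyl 4-methoxybenzyl ether; 15 C2 aldehyde
Product: 21 C2 carbinol (both C2 epimers), via Grignard reagent 20 (not isolated)
Conditions: 19, Mg, THF, rt (used at once); then 15, LaCl3·2LiCl, THF, −78 °C; AcOH, −78 °C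
Reagents that add atoms: none
Why: Grignard addition, promoted by LaCl3·2LiCl to suppress β-hydride reduction, reaches the non-enolisable aldehyde at −78 °C much faster than the hindered acetate or the tertiary amide, and the cold acidic quench forestalls 1,3-acetyl migration or attack of the alkoxide on the amide; C2 is deliberately not set here because chelate and open transition states point to opposite epimers.

Step 13
Reactants: 21 C2 carbinol
Product: 22 C2 ketone
Conditions: Dess–Martin periodinane, NaHCO3, CH2Cl2, rt
Reagents that add atoms: none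
Why: Dess–Martin oxidation merges both carbinol epimers into one ketone under neutral conditions tolerated by the 4-methoxybenzyl ether, acetate and amide.

Step 14
Reactants: 22 C2 ketone
Product: 23 (2S)-alcohol
Conditions: (R)-1-methyl-3,3-diphenyltetrahydro-1H,3H-pyrrolo[1,2-c][1,3,2]oxazaborole (the (R)-CBS catalyst, 20 mol%), catecholborane, toluene, −40 °C
Reagents that add atoms: none
Why: Corey–Bakshi–Shibata reduction, in which the (R)-oxazaborolidine distinguishes the fully substituted C1 flank from the C3 methylene flank (as with tert-alkyl methyl ketones) and directs hydride to the face giving the 2S carbinol under catalyst control, while catecholborane leaves amide, esters and alkenes alone.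

Step 15
Reactants: 23 (2S)-alcohol
Product: 24 (2S)-butanoate
Conditions: (PrCO)2O, Et3N, 4-(dimethylamino)pyridine, CH2Cl2, rt
Reagents that add atoms: butanoic anhydride, CCCC(=O)OC(=O)CCC
Why: Acylation of the hindered secondary alcohol by nucleophilic catalysis with 4-(dimethylamino)pyridine installs the butanoate without alkoxide formation, so the neighbouring acetate should not migrate.

Step 16
Reactants: 24 (2S)-butanoate
Product: 25 C8 aldehyde
Conditions: Cp2Zr(H)Cl, THF, rt
Reagents that add atoms: none
Why: Hydrozirconation of the tertiary amide carbonyl gives a zirconated hemiaminal that releases the aldehyde on work-up, a reduction known to be much faster for tertiary amides than for esters or trisubstituted alkenes.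

Step 17
Reactants: 25 C8 aldehyde; 26 methyl propanoate
Product: 28 β-hydroxy ester (C8/C17 diastereomer mixture), via methyl propanoate lithium enolate 27 (not isolated)
Conditions: 26, LiN(iPr)2, THF, −78 °C; then 25, −78 °C; AcOH, −78 °C
Reagents that add atoms: none
Why: Aldol addition of the ester lithium enolate to the aldehyde at −78 °C outruns any attack on the butanoate or acetate, and both new centres are removed in steps 18 and 19.

Step 18
Reactants: 28 β-hydroxy ester
Product: 29 β-keto ester
Conditions: Dess–Martin periodinane, NaHCO3, CH2Cl2, rt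
Reagents that add atoms: none
Why: Dess–Martin oxidation of a β-hydroxy ester gives the 2-methyl-3-oxo ester under neutral conditions that avoid retro-aldol cleavage.

Step 19
Reactants: 29 β-keto ester
Product: 31 (Z)-enol triflate, via sodium enolate 30 (not isolated)
Conditions: NaH, Et2O, 0 °C; Tf2O, −78 → 0 °C
Reagents that add atoms: trifluoromethanesulfonic anhydride, O=S(=O)(OS(=O)(=O)C(F)(F)F)C(F)(F)F
Why: O-sulfonylation of the β-keto ester enolate, whose U-shaped sodium chelate holds the enolate oxygen cis to the ester carbonyl, so trapping gives the Z enol triflate with the C8–O bond cis to C19.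

Step 20
Reactants: 31 (Z)-enol triflate
Product: 32 allylic alcohol at C7
Conditions: DDQ, CH2Cl2/pH 7 buffer, 0 °C
Reagents that add atoms: none
Why: Oxidative cleavage of the 4-methoxybenzyl ether by DDQ (hydride abstraction, then hydrolysis of the oxocarbenium ion) frees the allylic alcohol under neutral conditions compatible with the enol triflate, the esters and the Z alkene.

Step 21
Reactants: 32 allylic alcohol at C7
Product: 33 Z-enal enol triflate (cyclisation precursor)
Conditions: Dess–Martin periodinane, NaHCO3, CH2Cl2, 0 °C
Reagents that add atoms: none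
Why: Dess–Martin oxidation of the Z allylic alcohol under bicarbonate buffer gives the Z enal without acid- or base-mediated isomerisation to the E isomer.

Step 22
Reactants: 33 Z-enal enol triflate
Product: 36 11,12-deoxy target (C11=C12 alkene), via alkenylchromium species 34 (not isolated), via macrocyclic chromium alkoxide 35 (not isolated)
Conditions: CrCl2 (10 equiv), NiCl2 (2 mol%), degassed DMF, slow addition of 33 to 0.002 M, rt → 50 °C
Reagents that add atoms: none
Why: Zerovalent nickel formed from NiCl2 and CrCl2 inserts into the C8–O triflate bond with retention, transmetallation gives the alkenyl species of trivalent chromium 34, this adds 1,2 to the C7 enal carbonyl (Nozaki–Hiyama–Kishi reaction), and the chromium alkoxide 35 attacks the cis C19 methyl ester and expels methoxide. The closest known reactions are Nozaki–Hiyama–Kishi macrocyclisations of alkenyl triflates or iodides onto aldehydes and the one-pot butenolide formation from (Z)-β-halo or β-sulfonyloxy acrylates and aldehydes under the same NiCl2/CrCl2 conditions. The ten-membered ring closes by 10-exo-trig addition of C8 to the aldehyde carbon and the butenolide by 5-exo-trig acyl substitution at C19. C7 is the only new stereocentre and arises under substrate control: the tether is held by the Z C5=C6 bond and by the trans C2 and C9 anchors on ring C, and the closure that keeps the chromium-bound oxygen on the outer side of the forming ring, expected to be the 7R lactone, should predominate. The step needs chemoselectivity for the aldehyde over three esters (alkenylchromium reagents do not add to esters), retention of both alkene geometries (stereoretentive oxidative addition and transmetallation, neutral medium for the Z enal) and cyclisation over oligomerisation (slow addition at high dilution).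

Step 23
Reactants: 36 11,12-deoxy target
Product: 37 bromohydrin (C11 hydroxyl syn and C12 bromide anti to the C15 methyl)
Conditions: NBS, DME/H2O, 0 °C
Reagents that add atoms: N-bromosuccinimide, O=C1CCC(=O)N1Br; water, O
Why: Bromohydrin formation under reversible bromonium formation, where only the ion on the face anti to the axial C15 methyl can be opened by water at tertiary C11 in both the Markovnikov and the trans-diaxial (Fürst–Plattner) sense, which fixes C11 and C12; direct peracid epoxidation is expected to favour the opposite face, the C5=C6 alkene is deactivated by the allylic lactone oxygen and the butenolide alkene is electron-poor.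

Step 24
Reactants: 37 bromohydrin
Product: 38 target
Conditions: Ag2O, THF, rt
Reagents that add atoms: none
Why: Halohydrin closure (intramolecular Williamson reaction) in which the C11 oxygen displaces the antiperiplanar, silver-activated C12 bromide with inversion, placing the oxirane on the face of the C15 methyl (11S,12R) under non-basic conditions that spare the three ester groups.

**Compound list**

1 | (R)-carvone, (5R)-2-methyl-5-(prop-1-en-2-yl)cyclohex-2-en-1-one | CC1=CC[C@H](CC1=O)C(C)=C | starting material
2 | lithium cross-conjugated dienolate of 1 (O–C1=C6, carvone numbering) | CC1=CC[C@@H](C(C)=C)C=C1[O-].[Li+] | intermediate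
3 | (5R,6R)-6-[(benzyloxy)methyl]-2-methyl-5-(prop-1-en-2-yl)cyclohex-2-en-1-one (major epimer, CH2OBn trans to isopropenyl; the 6-epimer is carried along) | CC1=CC[C@@H](C(C)=C)[C@H](COCc2ccccc2)C1=O | intermediate
4 | lithium dienolate of 3 | CC1=CC[C@@H](C(C)=C)C(COCc2ccccc2)=C1[O-].[Li+] | intermediate
5 | (5S,6S)-6-[(benzyloxy)methyl]-2,6-dimethyl-5-(prop-1-en-2-yl)cyclohex-2-en-1-one (CH2OBn cis, CH3 trans to isopropenyl; C6 becomes C1, C5 becomes C14) | CC1=CC[C@@H](C(C)=C)[C@@](C)(COCc2ccccc2)C1=O | intermediate
6 | 2,3-epoxy ketone of 5, oxirane trans to isopropenyl (C10 ketone, 11,12-oxirane) | C[C@@]12O[C@@H]1C[C@@H](C(C)=C)[C@@](C)(COCc1ccccc1)C2=O | intermediate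
7 | methoxy hydroperoxide of 6 (2-hydroperoxy-2-methoxypropan-2-yl at C14, mixture at that carbon) | C[C@@]12O[C@@H]1C[C@@H](C(C)(OC)OO)[C@@](C)(COCc1ccccc1)C2=O | intermediate
8 | peroxyacetate of 7 | C[C@@]12O[C@@H]1C[C@@H](C(C)(OC)OOC(C)=O)[C@@](C)(COCc1ccccc1)C2=O | intermediate
9 | epoxy ketone with C14 acetoxy in place of isopropenyl, same configuration (acetoxy cis to CH2OBn, trans to the oxirane) | C[C@@]12O[C@@H]1C[C@@H](OC(C)=O)[C@@](C)(COCc1ccccc1)C2=O | intermediate
10 | hydrazone of 9 | C[C@@]12O[C@@H]1C[C@@H](OC(C)=O)[C@@](C)(COCc1ccccc1)C2=NN | intermediate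
11 | 5-acetoxy-4-[(benzyloxy)methyl]-2,4-dimethylcyclohex-2-en-1-ol; hydroxyl (C12) trans to acetoxy (C14), CH2OBn cis to acetoxy | CC1=C[C@](C)(COCc2ccccc2)[C@H](OC(C)=O)C[C@H]1O | intermediate
12 | 1-(dimethylamino)vinyl ether of 11 (ketene N,O-acetal) | CC1=C[C@](C)(COCc2ccccc2)[C@H](OC(C)=O)C[C@H]1OC(=C)N(C)C | intermediate
13 | 2-{5-acetoxy-6-[(benzyloxy)methyl]-2,6-dimethylcyclohex-2-en-1-yl}-N,N-dimethylacetamide; side chain (at C10) cis to the C1 methyl, trans to CH2OBn and to acetoxy | C(OCc1ccccc1)[C@@]1(C)[C@H](CC(=O)N(C)C)C(C)=CC[C@H]1OC(C)=O | intermediate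
14 | primary alcohol from 13 (hydroxymethyl at C1), same ring configuration | OC[C@@]1(C)[C@H](CC(=O)N(C)C)C(C)=CC[C@H]1OC(C)=O | intermediate
15 | C2 aldehyde (formyl at C1), same ring configuration | O=C[C@@]1(C)[C@H](CC(=O)N(C)C)C(C)=CC[C@H]1OC(C)=O | intermediate
16 | 4-methyl-5,6-dihydro-2H-pyran-2-one | CC1=CC(=O)OCC1 | starting material
17 | (2Z)-3-methylpent-2-ene-1,5-diol | OCC/C(C)=C\CO | intermediate
18 | (2Z)-1,5-dibromo-3-methylpent-2-ene | BrCC/C(C)=C\CBr | intermediate
19 | 1-({[(2Z)-5-bromo-3-methylpent-2-en-1-yl]oxy}methyl)-4-methoxybenzene | BrCC/C(C)=C\COCc1ccc(OC)cc1 | intermediate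
20 | Grignard reagent of 19 (bromomagnesium at C3) | Br[Mg]CC/C(C)=C\COCc1ccc(OC)cc1 | intermediate
21 | C2 carbinol from 15 and 20, both C2 epimers, 5Z | OC(CC/C(C)=C\COCc1ccc(OC)cc1)[C@@]1(C)[C@H](CC(=O)N(C)C)C(C)=CC[C@H]1OC(C)=O | intermediate
22 | C2 ketone, 5Z | O=C(CC/C(C)=C\COCc1ccc(OC)cc1)[C@@]1(C)[C@H](CC(=O)N(C)C)C(C)=CC[C@H]1OC(C)=O | intermediate
23 | (2S)-alcohol, 5Z | O[C@@H](CC/C(C)=C\COCc1ccc(OC)cc1)[C@@]1(C)[C@H](CC(=O)N(C)C)C(C)=CC[C@H]1OC(C)=O | intermediate
24 | (2S)-butanoate, C14 acetate, C8 dimethylamide, C7 4-methoxybenzyl ether | CCCC(=O)O[C@@H](CC/C(C)=C\COCc1ccc(OC)cc1)[C@@]1(C)[C@H](CC(=O)N(C)C)C(C)=CC[C@H]1OC(C)=O | intermediate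
25 | C8 aldehyde (2-oxoethyl at C10) | CCCC(=O)O[C@@H](CC/C(C)=C\COCc1ccc(OC)cc1)[C@@]1(C)[C@H](CC=O)C(C)=CC[C@H]1OC(C)=O | intermediate
26 | methyl propanoate | CCC(=O)OC | starting material
27 | lithium enolate of 26 | CC=C([O-])OC.[Li+] | intermediate
28 | methyl 3-hydroxy-2-methylbutanoate arm at C10 (C8 carbinol, mixture at C8 and C17) | CCCC(=O)O[C@@H](CC/C(C)=C\COCc1ccc(OC)cc1)[C@@]1(C)[C@H](CC(O)C(C)C(=O)OC)C(C)=CC[C@H]1OC(C)=O | intermediate
29 | β-keto ester (C8 ketone, C17 methyl, C19 methyl ester; mixture at C17) | CCCC(=O)O[C@@H](CC/C(C)=C\COCc1ccc(OC)cc1)[C@@]1(C)[C@H](CC(=O)C(C)C(=O)OC)C(C)=CC[C@H]1OC(C)=O | intermediate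
30 | sodium (Z)-enolate of 29 | CCCC(=O)O[C@@H](CC/C(C)=C\COCc1ccc(OC)cc1)[C@@]1(C)[C@H](C/C([O-])=C(C)/C(=O)OC)C(C)=CC[C@H]1OC(C)=O.[Na+] | intermediate
31 | (Z)-enol triflate (C8–OTf cis to C19), C7 4-methoxybenzyl ether | CCCC(=O)O[C@@H](CC/C(C)=C\COCc1ccc(OC)cc1)[C@@]1(C)[C@H](C/C(OS(=O)(=O)C(F)(F)F)=C(C)/C(=O)OC)C(C)=CC[C@H]1OC(C)=O | intermediate
32 | C7 allylic alcohol, 5Z | CCCC(=O)O[C@@H](CC/C(C)=C\CO)[C@@]1(C)[C@H](C/C(OS(=O)(=O)C(F)(F)F)=C(C)/C(=O)OC)C(C)=CC[C@H]1OC(C)=O | intermediate
33 | ring-C diester with the (Z)-enal arm at C1 (via C2) and the (Z)-β-triflyloxy enoate arm at C10 | CCCC(=O)O[C@@H](CC/C(C)=C\C=O)[C@@]1(C)[C@H](C/C(OS(=O)(=O)C(F)(F)F)=C(C)/C(=O)OC)C(C)=CC[C@H]1OC(C)=O | intermediate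
34 | C8 alkenyl dichlorochromium species (trivalent chromium) from 33 | CCCC(=O)O[C@@H](CC/C(C)=C\C=O)[C@@]1(C)[C@H](C/C([Cr](Cl)Cl)=C(C)/C(=O)OC)C(C)=CC[C@H]1OC(C)=O | intermediate
35 | ten-membered C7 chromium alkoxide (trivalent chromium) with the cis C19 methyl ester | CCCC(=O)O[C@H]1CC/C(C)=C\[C@@H](O[Cr](Cl)Cl)/C(=C(/C)C(=O)OC)C[C@@H]2C(C)=CC[C@@H](OC(C)=O)[C@@]12C | intermediate
36 | 11,12-deoxy target: 14-acetoxy-2-butanoyloxy briarane 5Z,8(17),11-triene butenolide | CCCC(=O)O[C@H]1CC/C(C)=C\[C@H]2OC(=O)C(C)=C2C[C@@H]2C(C)=CC[C@@H](OC(C)=O)[C@@]12C | intermediate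
37 | bromohydrin of 36: C11 hydroxyl cis to the C15 methyl, C12 bromide trans to it | CCCC(=O)O[C@H]1CC/C(C)=C\[C@H]2OC(=O)C(C)=C2C[C@@H]2[C@](C)(O)[C@@H](Br)C[C@@H](OC(C)=O)[C@@]12C | intermediate
38 | CNP0220791.1, (1R,2S,5Z,7R,10S,11S,12R,14R)-14-acetoxy-2-butanoyloxy-11,12-epoxy briarane butenolide | CCCC(=O)O[C@H]1CC/C(C)=C\[C@H]2OC(=O)C(C)=C2C[C@@H]2[C@]3(C)O[C@@H]3C[C@@H](OC(C)=O)[C@@]12C | target

**Step count and risks**

Total: 24 steps. Longest linear sequence: 21 steps from (R)-carvone (steps 1–8 and 12–24); the chain bromide takes 3 steps (9–11).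

Steps most likely to fail:

1. Step 22. The alkenylchromium reagent may add to the other face of the enal, so that the ring closes but with the wrong configuration at C7 (poor facial selectivity in the macrocyclisation). Fallback, setting out from 33 and rejoining at 36: the cyclisation is run as before and the epimeric lactone, 7-epi-36 F1, is kept. DBU in toluene removes its C7 proton (γ to the lactone carbonyl and allylic) to give the aromatic 2-oxidofuran amidinium salt F2. Reversible reprotonation at C7 lets the epimers equilibrate toward the less strained lactone; 36 is separated and F1 recycled. C7 is then set by thermodynamic protonation of a planar furanolate, not by the face selectivity of the C–C bond formation.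

2. Step 5. Hydrazone formation at a carbonyl flanked by quaternary C1 and the oxirane may be slow, and hydrazinolysis of the acetate may compete. Fallback, setting out from 9 and rejoining at 11: NaBH4 with CeCl3·7H2O in MeOH reduces the ketone to the epoxy alcohol F3 (either C10 epimer serves). 1,1'-Thiocarbonyldiimidazole converts it into the imidazolylthiocarbonate F4. Bu3SnH with azobisisobutyronitrile in toluene at 80 °C generates the C10 radical, which opens the adjacent oxirane by β-scission of the C11–O bond; hydrogen transfer to the C12 alkoxyl radical gives 11 with C12 unchanged.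

3. Step 23. Bromonium formation may occur at the C5=C6 alkene, or the ring-C bromonium ion may be opened in the opposite regio- and facial sense if the half-chair of ring C is inverted in the macrocycle; closure would then give the epimeric oxirane. Fallback, from 36 directly to 38 (no new compound, F0): direct oxygen transfer with dimethyldioxirane in acetone at −20 °C. A concerted epoxidation places oxygen on the face the electrophile attacks and is therefore stereochemically complementary to the halohydrin route.

Further compounds
F1 | step 22 | 7-epi-36 (C7 epimer of the 11,12-deoxy target) | CCCC(=O)O[C@H]1CC/C(C)=C\[C@@H]2OC(=O)C(C)=C2C[C@@H]2C(C)=CC[C@@H](OC(C)=O)[C@@]12C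
F2 | step 22 | 2-oxidofuran of 36 as its DBU-H salt | CCCC(=O)O[C@H]1CC/C(C)=C\c2oc([O-])c(C)c2C[C@@H]2C(C)=CC[C@@H](OC(C)=O)[C@@]12C.C1CCC2=[NH+]CCCN2CC1
F3 | step 5 | epoxy alcohol from 9 (C10 carbinol, either epimer) | C[C@@]12O[C@@H]1C[C@@H](OC(C)=O)[C@@](C)(COCc1ccccc1)C2O
F4 | step 5 | O-(imidazol-1-ylthiocarbonyl) derivative of F3 | C[C@@]12O[C@@H]1C[C@@H](OC(C)=O)[C@@](C)(COCc1ccccc1)C2OC(=S)n1ccnc1
F0 | step 23 | none | none
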